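Readings and results were computed with made-up constants, noise included.

At the last reading the elm run holds less E than the maple run, 52% against 58% at 8.00 h, and elm carries more D, 0.150 M against 0.111 M, with L equal.

| flask | E | D | L | remark | time |
|---|---|---|---|---|---|
| elm | 0.050 M | 3 equiv | 0.037 M | run made earlier |  |
| maple | 0.037 M | 3 equiv | 0.037 M | run made earlier |  |
| Tuesday's | 0.074 M | 3.00 equiv | 0.0370 M |  | 20 h |
| Wednesday's | 0.074 M | 4.50 equiv | 0.0370 M |  | 20 h |

| run | time / h | E / % | X / % |
|---|---|---|---|
| elm | 0.500 | 95 | 4 |
| elm | 1.00 | 93 | 7 |
| elm | 2.00 | 82 | 15 |
| elm | 4.00 | 70 | 26 |
| elm | 8.00 | 52 | 41 |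
| maple | 1.33 | 86 | 9 |
| maple | 3.00 | 80 | 15 |
| maple | 4.00 | 73 | 21 |
| maple | 6.00 | 66 | 28 |
| maple | 8.00 | 58 | 31 |

(scatter of a reading: 1.5 percentage points)

- the numbers in the tables scatter by 1.5 percentage points (one standard deviation)

- part of the E that has reacted at the end, Tuesday's
- part of the E that has reacted at the end, Wednesday's
- what raising the equivalents of D from its lowest to its highest value here does to the part of the E that has reacted (changes below 5 percentage points count as none) (it falls / no change / it rises)

That comparison fits a clock set by D, though the charge of E differs between the two runs as well. If E reacts with D, and D stands well above E, E decays exponentially (the pseudo-first-order picture). Then n, the number of lifetimes E has lived through, is the logarithm of charged E over E left, and n should equal κ[D]t. Here κ, the clock constant, is n divided by the D charged and the time, and the last elm reading gives 0.545 /M/h. The last maple reading gives 0.613 /M/h. E and X together fall short of the charge at elm's last reading, so κ is a lumped reading, not the constant of one step.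

Tuesday's flask, with 0.222 M of D over 20 h, then has n = 2.42, which puts the part of E reacted at 91.1%. Wednesday's, with 0.333 M of D, has n = 3.63, which gives 97.3%, a rise of 6.2 percentage points. Both figures take D as standing at its charge throughout, while the reaction spends D, and they are offered as upper marks.

The forecast stands lower, at 85% (77% to 91%) for Tuesday's and 93% (83% to 97%) for Wednesday's, and on the trend it says it rises: “That is a rise of more than 5 points, though the margin is modest”.

The flask gives 84.8% for Tuesday's and 94.5% for Wednesday's; on raising the equivalents of D, the answer to the trend is it rises, by 9.7 points.

    E + D → J + X (k = 0.545 /M/h)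
    D + J ⇌ Z, settled at all times (K = 8800 /M)
    E + L → G (k = 0.458 /M/h)
    J → Q (k = 0.0303 /h)

The rise between the two flasks is due to the higher equivalents of D: Wednesday's flask set back to Tuesday's equivalents reaches 84.8% against 94.5%. Wednesday's result stands under its mark in part because D falls as the run goes: with D held at its charge, the same flask reaches 98.0% against 94.5%. The same clock serves a neighbour of Wednesday's charged with 1.10 equiv of D, where n = 0.887 puts the mark at 58.8%. That flask reaches 54.0%, with 34.7% of its charged D still free at 20.0 h.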